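**Plan**

- Retrosynthetic cuts: the eight O–H bonds (back to methyl ethers); the aryl–vinyl bond of the stilbene at C6 of unit 1 (Heck); C2–C3 of unit 1 (carbene C–H insertion) and C3–C6' (aryllithium plus aldehyde); ring E as a whole, through its ipso–ortho bond, back to a carbonyl chain on C3'; C2'–C3' of unit 2 (carbene C–H insertion).
- Feature that allows the central step: in unit 2 (O1', C2' carrying the 2,4-dihydroxyphenyl group, C3', benzo ring D whose C6' is bonded to C3 of unit 1) the 3,5-dihydroxyphenyl ring E on C3' is a resorcinol, a decarboxylated tetraketide. Its ipso carbon can therefore start as the carboxyl carbon of a dihydrobenzofuran-3-carboxylic acid and its other five carbons as a keto-dioxinone.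
- Forward order: furan ring of unit 2 (step 6), ring E (step 10), C3–C6' link (step 14), furan ring of unit 1 (step 17), stilbene (step 19), free phenols (step 20); one salicylaldehyde (2) supplies both benzo rings A and D.
- Stereochemistry: C2' from the chiral dirhodium carboxylate in step 6, C3' by base equilibration to trans (step 7); C3 from the second chiral dirhodium carboxylate in step 17, C2 by acid equilibration to trans (step 18); the E-alkene from the Heck reaction.

Key step: step 10

Assumption: the sense of induction of both dirhodium catalysts is assigned by analogy with the closest dihydrobenzofuran-forming insertions as recalled (S-configured phthalimido carboxylates giving the 2R cis series), not verified; if either insertion ran in the opposite sense, the mirror-image catalyst would be used with nothing else changed.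

**Route**

Step 1
Reactants: 1 4-bromo-2,6-dimethoxybenzaldehyde (commercial)
Product: 2 4-bromo-2-hydroxy-6-methoxybenzaldehyde
Conditions: BCl3 (1.2 equiv), CH2Cl2, −78 → 0 °C; H2O
Reagents that add atoms: none
Why: BCl3 chelates between the aldehyde oxygen and one ortho methoxy group, so a single chelation-directed aryl methyl ether cleavage takes place and the second methoxy group is left intact.

Step 2
Reactants: 2 4-bromo-2-hydroxy-6-methoxybenzaldehyde; 3 (2,4-dimethoxyphenyl)methanol
Product: 4 4-bromo-2-[(2,4-dimethoxybenzyl)oxy]-6-methoxybenzaldehyde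
Conditions: PPh3, DIAD, THF, 0 °C → rt
Reagents that add atoms: none
Why: Mitsunobu etherification of the acidic salicylaldehyde-type phenol with the primary benzylic alcohol gives the aryl benzyl ether under neutral conditions and avoids the unstable 2,4-dimethoxybenzyl halide.

Step 3
Reactants: 4 4-bromo-2-[(2,4-dimethoxybenzyl)oxy]-6-methoxybenzaldehyde
Product: 6 2-{4-bromo-2-[(2,4-dimethoxybenzyl)oxy]-6-methoxyphenyl}acetonitrile, via alkenyl formamide 5 (not isolated)
Conditions: TosMIC, KOt-Bu, DME, −40 °C; then MeOH, 65 °C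
Reagents that add atoms: p-toluenesulfonylmethyl isocyanide (TosMIC), Cc1ccc(cc1)S(=O)(=O)C[N+]#[C-]
Why: In the van Leusen reductive cyanation the TosMIC anion adds to the aldehyde, the oxazoline opens to the N-formyl alkenyl sulfone, and methanolysis expels formate and sulfinate to leave the one-carbon-homologated nitrile without any acid that would endanger the dimethoxybenzyl ether.

Step 4
Reactants: 6 2-{4-bromo-2-[(2,4-dimethoxybenzyl)oxy]-6-methoxyphenyl}acetonitrile
Product: 8 methyl 2-{4-bromo-2-[(2,4-dimethoxybenzyl)oxy]-6-methoxyphenyl}acetate, via arylacetic acid 7 (not isolated)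
Conditions: KOH, EtOH–H2O, reflux; 1 M HCl, 0 °C (pH 3); then MeI, K2CO3, DMF, rt
Reagents that add atoms: water, O; iodomethane, CI
Why: Alkaline nitrile hydrolysis to the arylacetic acid followed by O-methylation of the carboxylate is standard and leaves the acid-labile benzylic ether and the aryl bromide untouched.

Step 5
Reactants: 8 methyl 2-{4-bromo-2-[(2,4-dimethoxybenzyl)oxy]-6-methoxyphenyl}acetate
Product: 9 methyl 2-{4-bromo-2-[(2,4-dimethoxybenzyl)oxy]-6-methoxyphenyl}-2-diazoacetate
Conditions: p-ABSA, DBU, MeCN, 0 °C → rt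
Reagents that add atoms: 4-acetamidobenzenesulfonyl azide (p-ABSA), CC(=O)Nc1ccc(cc1)S(=O)(=O)N=[N+]=[N-]
Why: Regitz diazo transfer from the sulfonyl azide to the DBU-generated ester enolate gives the aryldiazoacetate, the benzylic ester position being the only acidic site.

Step 6
Reactants: 9 methyl 2-{4-bromo-2-[(2,4-dimethoxybenzyl)oxy]-6-methoxyphenyl}-2-diazoacetate
Product: 10 methyl (2S,3R)-6-bromo-2-(2,4-dimethoxyphenyl)-4-methoxy-2,3-dihydro-1-benzofuran-3-carboxylate (cis ester)
Conditions: Rh2(R-PTTL)4 [dirhodium tetrakis(N-phthaloyl-(R)-tert-leucinate)] (1 mol%), toluene, −60 °C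
Reagents that add atoms: none
Why: Intramolecular 1,5 C–H insertion of the rhodium carbene into the doubly activated benzylic ether C–H bond closes the furan ring, this catalyst family being known to give cis-2-aryl-2,3-dihydrobenzofuran-3-carboxylates with high enantiocontrol at the aryl-bearing carbon (C2' set as S by the R-configured catalyst), while the methyl C–H bonds of the other ortho ether are far less reactive.

Step 7
Reactants: 10 cis ester
Product: 12 (2S,3S)-6-bromo-2-(2,4-dimethoxyphenyl)-4-methoxy-2,3-dihydro-1-benzofuran-3-carboxylic acid (trans acid), via trans methyl ester 11 (not isolated)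
Conditions: NaOMe, MeOH, 50 °C; then H2O, 60 °C; 1 M HCl, 0 °C (pH 3)
Reagents that add atoms: water, O
Why: Methoxide equilibrates the ester at C3' through its enolate to the thermodynamically preferred trans isomer with C2' untouched, and saponification then freezes that configuration in the non-enolisable carboxylate, ring opening by beta-elimination being stereoelectronically disfavoured in the five-membered ring.

Step 8
Reactants: 13 2,2,6-trimethyl-4H-1,3-dioxin-4-one
Product: 15 2,2-dimethyl-6-(2-oxopropyl)-4H-1,3-dioxin-4-one (keto-dioxinone), via lithium dienolate 14 (not isolated)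
Conditions: LiN(SiMe3)2, THF, −78 °C; AcCl (0.5 equiv), −78 °C; 1 M HCl
Reagents that add atoms: acetyl chloride, CC(=O)Cl
Why: Gamma-deprotonation of the dioxinone gives the vinylogous enolate, which is C-acylated at its exocyclic carbon in a Claisen-type reaction, half an equivalent of acetyl chloride being used because the more acidic product consumes a second enolate.

Step 9
Reactants: 12 trans acid; 15 keto-dioxinone
Product: 18 6-{4-[(2S,3S)-6-bromo-2-(2,4-dimethoxyphenyl)-4-methoxy-2,3-dihydro-1-benzofuran-3-yl]-2,4-dioxobutyl}-2,2-dimethyl-4H-1,3-dioxin-4-one (diketo-dioxinone), via acyl imidazolide 16 (not isolated), via dilithium dianion 17 (not isolated)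
Conditions: 12, CDI, THF, rt; separately 15 (3 equiv), LiN(i-Pr)2 (6 equiv), THF, −78 °C; add the imidazolide solution, −78 → −40 °C; AcOH
Reagents that add atoms: none
Why: In this Claisen-type C-acylation of a 1,3-dicarbonyl dianion the more basic terminal enolate carbon attacks the acyl imidazolide at low temperature, the resulting 1,3-diketone is protected as its enolate against further addition, and the excess dianion absorbs the liberated imidazole.

Step 10
Reactants: 18 diketo-dioxinone
Product: 19 5-[(2S,3S)-6-bromo-2-(2,4-dimethoxyphenyl)-4-methoxy-2,3-dihydro-1-benzofuran-3-yl]-7-hydroxy-2,2-dimethyl-4H-1,3-benzodioxin-4-one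
Conditions: Et3N, CH2Cl2, rt
Reagents that add atoms: none
Why: Et3N enolises the 1,3-diketone, the nucleophilic C5 of the dioxinone (the alpha-carbon of the vinylogous carbonate) adds to the ketone attached to C3' in an intramolecular aldol reaction, and loss of water with tautomerisation of the remaining ketone gives the aromatic ring. This is the established base-mediated aromatisation of diketo-dioxinones to isopropylidene-protected beta-resorcylates, a biomimetic polyketide cyclisation. Ring E closes in a 6-(enolendo)-exo-trig mode, forming the bond between its ipso carbon and the ortho carbon that carries the masked carboxyl group. No stereocentre is created; C2' and C3' are carried through, and since C3' is alpha to a ketone only before the closure, any enolisation there returns the trans isomer favoured by the fixed C2' aryl group. The required aldol regioselectivity is secured by the chain itself: attack by any other carbon would give a four- or eight-membered ring, and the dioxinone carbonyl lies trans to the side chain across the ring double bond and cannot be reached.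

Step 11
Reactants: 19 benzodioxinone
Product: 21 5-[(2S,3S)-6-bromo-2-(2,4-dimethoxyphenyl)-4-methoxy-2,3-dihydro-1-benzofuran-3-yl]benzene-1,3-diol, via resorcylic acid 20 (not isolated)
Conditions: KOH (aq.), 1,4-dioxane, 120 °C (sealed tube); 1 M HCl, 0 °C (pH 4)
Reagents that add atoms: none
Why: Hydroxide opens the benzodioxinone to the beta-resorcylic acid with loss of acetone, and this electron-rich 2,4-dihydroxybenzoic acid decarboxylates by ipso-protonation in the hot medium, as orsellinic acid gives orcinol.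

Step 12
Reactants: 21 resorcinol
Product: 22 (2S,3S)-6-bromo-2-(2,4-dimethoxyphenyl)-3-(3,5-dimethoxyphenyl)-4-methoxy-2,3-dihydro-1-benzofuran
Conditions: MeI, K2CO3, acetone, reflux
Reagents that add atoms: iodomethane, CI
Why: Williamson O-methylation of both phenols protects ring E for the organolithium chemistry that follows.

Step 13
Reactants: 2 4-bromo-2-hydroxy-6-methoxybenzaldehyde; 23 4-methoxybenzyl chloride
Product: 24 4-bromo-2-methoxy-6-[(4-methoxybenzyl)oxy]benzaldehyde
Conditions: K2CO3, DMF, 60 °C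
Reagents that add atoms: none
Why: Williamson etherification of the phenol with the benzylic chloride installs the 4-methoxybenzyl ether whose CH2 group becomes C2 of unit 1 together with its aryl substituent.

Step 14
Reactants: 22 aryl bromide; 24 aldehyde
Product: 26 {4-bromo-2-methoxy-6-[(4-methoxybenzyl)oxy]phenyl}[(2S,3S)-2-(2,4-dimethoxyphenyl)-3-(3,5-dimethoxyphenyl)-4-methoxy-2,3-dihydro-1-benzofuran-6-yl]methanol (both carbinol epimers), via aryllithium 25 (not isolated)
Conditions: n-BuLi (1.05 equiv), THF, −78 °C, 10 min; then 24, −78 °C; H2O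
Reagents that add atoms: none
Why: Bromine–lithium exchange at −78 °C outruns any deprotonation, and the aryllithium adds to the aldehyde far faster than it can exchange with the aryl bromide of the partner, forming the C3–C6' bond with a carbinol configuration that is irrelevant.

Step 15
Reactants: 26 diaryl carbinol
Product: 27 {4-bromo-2-methoxy-6-[(4-methoxybenzyl)oxy]phenyl}[(2S,3S)-2-(2,4-dimethoxyphenyl)-3-(3,5-dimethoxyphenyl)-4-methoxy-2,3-dihydro-1-benzofuran-6-yl]methanone
Conditions: Dess–Martin periodinane, CH2Cl2, rt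
Reagents that add atoms: none
Why: Dess–Martin oxidation of a diaryl carbinol to the benzophenone is general and tolerates the electron-rich rings and the benzylic ethers.

Step 16
Reactants: 27 diaryl ketone
Product: 28 hydrazone of 27 (C=N geometry not defined)
Conditions: N2H4·H2O (excess), AcOH (cat.), EtOH, 90 °C (sealed tube)
Reagents that add atoms: hydrazine (used as the hydrate), NN
Why: Acid-catalysed condensation of hydrazine with the diaryl ketone gives the N-unsubstituted hydrazone, a large excess of hydrazine and heat being used because two ortho alkoxy groups shield the carbonyl group and because excess reagent suppresses azine formation.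

Step 17
Reactants: 28 hydrazone
Product: 30 (2S,3S)-6-[(2R,3S)-6-bromo-4-methoxy-2-(4-methoxyphenyl)-2,3-dihydro-1-benzofuran-3-yl]-2-(2,4-dimethoxyphenyl)-3-(3,5-dimethoxyphenyl)-4-methoxy-2,3-dihydro-1-benzofuran (unit 1 cis), via diaryldiazomethane 29 (not isolated)
Conditions: MnO2, CH2Cl2, 0 °C; filter; Rh2(S-PTAD)4 [dirhodium tetrakis((S)-(1-adamantyl)(N-phthalimido)acetate)] (1 mol%), CH2Cl2, 0 °C
Reagents that add atoms: none
Why: Oxidation of the hydrazone gives the diaryldiazomethane, whose donor/donor rhodium carbene inserts into the benzylic C–H bond of the 4-methoxybenzyl ether in a 1,5 fashion, a reaction class known to give cis-2,3-diaryl-2,3-dihydrobenzofurans with high enantiocontrol, so that the catalyst and not the remote stereocentres of unit 2 fixes C3 (S) with C2 formed cis to it (R).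

Step 18
Reactants: 30 cis compound
Product: 31 (2S,3S)-6-[(2S,3S)-6-bromo-4-methoxy-2-(4-methoxyphenyl)-2,3-dihydro-1-benzofuran-3-yl]-2-(2,4-dimethoxyphenyl)-3-(3,5-dimethoxyphenyl)-4-methoxy-2,3-dihydro-1-benzofuran (unit 1 trans)
Conditions: CF3CO2H, CH2Cl2, 0 °C
Reagents that add atoms: none
Why: Protonation of O1 and reversible heterolysis of the C2–O1 bond give a 4-methoxybenzylic cation that recloses to the thermodynamically favoured trans-2,3-diaryl isomer (C2 becomes S) while C3 is not involved, and the analogous reversible opening at C2' can only return the trans ring of unit 2.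

Step 19
Reactants: 31 aryl bromide; 32 4-methoxystyrene
Product: 33 (2S,3S)-2-(2,4-dimethoxyphenyl)-3-(3,5-dimethoxyphenyl)-4-methoxy-6-{(2S,3S)-4-methoxy-2-(4-methoxyphenyl)-6-[(E)-2-(4-methoxyphenyl)ethenyl]-2,3-dihydro-1-benzofuran-3-yl}-2,3-dihydro-1-benzofuran (octamethyl ether)
Conditions: Pd(OAc)2 (5 mol%), P(o-tol)3, Et3N, DMF, 100 °C
Reagents that add atoms: none
Why: The Heck reaction of the unhindered aryl bromide with the styrene proceeds by syn insertion and syn beta-hydride elimination to give the E-stilbene, and the base-stable dihydrobenzofurans are unaffected.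

Step 20
Reactants: 33 octamethyl ether
Product: 34 CNP0118407.1
Conditions: BCl3, n-Bu4NI (excess of each), CH2Cl2, −78 → 0 °C; MeOH–H2O
Reagents that add atoms: none
Why: BCl3 activated by iodide cleaves aryl methyl ethers by SN2 attack of iodide on the boron-complexed methyl group at low temperature, a milder alternative to BBr3 for acid-sensitive 2-aryl-dihydrobenzofurans, and the stilbene is remote from both benzylic C–O bonds so that no intramolecular cation–alkene cyclisation is available.

**Compound list**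

1 | 4-bromo-2,6-dimethoxybenzaldehyde | COc1cc(Br)cc(OC)c1C=O | starting material
2 | 4-bromo-2-hydroxy-6-methoxybenzaldehyde | COc1cc(Br)cc(O)c1C=O | intermediate
3 | (2,4-dimethoxyphenyl)methanol | COc1ccc(CO)c(OC)c1 | starting material
4 | 4-bromo-2-[(2,4-dimethoxybenzyl)oxy]-6-methoxybenzaldehyde | COc1ccc(COc2cc(Br)cc(OC)c2C=O)c(OC)c1 | intermediate
5 | N-{2-[4-bromo-2-(2,4-dimethoxybenzyloxy)-6-methoxyphenyl]-1-tosylethenyl}formamide (present as its potassium salt; alkene geometry not defined) | COc1ccc(COc2cc(Br)cc(OC)c2C=C(NC=O)S(=O)(=O)c2ccc(C)cc2)c(OC)c1 | intermediate (not isolated)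
6 | 2-{4-bromo-2-[(2,4-dimethoxybenzyl)oxy]-6-methoxyphenyl}acetonitrile | COc1ccc(COc2cc(Br)cc(OC)c2CC#N)c(OC)c1 | intermediate
7 | 2-{4-bromo-2-[(2,4-dimethoxybenzyl)oxy]-6-methoxyphenyl}acetic acid | COc1ccc(COc2cc(Br)cc(OC)c2CC(=O)O)c(OC)c1 | intermediate (not isolated)
8 | methyl 2-{4-bromo-2-[(2,4-dimethoxybenzyl)oxy]-6-methoxyphenyl}acetate | COc1ccc(COc2cc(Br)cc(OC)c2CC(=O)OC)c(OC)c1 | intermediate
9 | methyl 2-{4-bromo-2-[(2,4-dimethoxybenzyl)oxy]-6-methoxyphenyl}-2-diazoacetate | COc1ccc(COc2cc(Br)cc(OC)c2C(=[N+]=[N-])C(=O)OC)c(OC)c1 | intermediate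
10 | methyl (2S,3R)-6-bromo-2-(2,4-dimethoxyphenyl)-4-methoxy-2,3-dihydro-1-benzofuran-3-carboxylate (cis) | Brc1cc(OC)c2c(c1)O[C@H](c1ccc(OC)cc1OC)[C@@H]2C(=O)OC | intermediate
11 | methyl (2S,3S)-6-bromo-2-(2,4-dimethoxyphenyl)-4-methoxy-2,3-dihydro-1-benzofuran-3-carboxylate (trans) | Brc1cc(OC)c2c(c1)O[C@H](c1ccc(OC)cc1OC)[C@H]2C(=O)OC | intermediate (not isolated)
12 | (2S,3S)-6-bromo-2-(2,4-dimethoxyphenyl)-4-methoxy-2,3-dihydro-1-benzofuran-3-carboxylic acid (trans) | Brc1cc(OC)c2c(c1)O[C@H](c1ccc(OC)cc1OC)[C@H]2C(=O)O | intermediate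
13 | 2,2,6-trimethyl-4H-1,3-dioxin-4-one | CC1=CC(=O)OC(C)(C)O1 | starting material
14 | lithium 2,2-dimethyl-6-methylidene-6H-1,3-dioxin-4-olate (dienolate of 13) | [Li+].C=C1C=C([O-])OC(C)(C)O1 | intermediate (not isolated)
15 | 2,2-dimethyl-6-(2-oxopropyl)-4H-1,3-dioxin-4-one | CC(=O)CC1=CC(=O)OC(C)(C)O1 | intermediate
16 | [(2S,3S)-6-bromo-2-(2,4-dimethoxyphenyl)-4-methoxy-2,3-dihydro-1-benzofuran-3-yl](1H-imidazol-1-yl)methanone | Brc1cc(OC)c2c(c1)O[C@H](c1ccc(OC)cc1OC)[C@H]2C(=O)n1ccnc1 | intermediate (not isolated)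
17 | dilithium dianion (bis-enolate) of 15 | [Li+].[Li+].C=C([O-])C=C1C=C([O-])OC(C)(C)O1 | intermediate (not isolated)
18 | 6-{4-[(2S,3S)-6-bromo-2-(2,4-dimethoxyphenyl)-4-methoxy-2,3-dihydro-1-benzofuran-3-yl]-2,4-dioxobutyl}-2,2-dimethyl-4H-1,3-dioxin-4-one | Brc1cc(OC)c2c(c1)O[C@H](c1ccc(OC)cc1OC)[C@H]2C(=O)CC(=O)CC1=CC(=O)OC(C)(C)O1 | intermediate
19 | 5-[(2S,3S)-6-bromo-2-(2,4-dimethoxyphenyl)-4-methoxy-2,3-dihydro-1-benzofuran-3-yl]-7-hydroxy-2,2-dimethyl-4H-1,3-benzodioxin-4-one | Brc1cc(OC)c2c(c1)O[C@H](c1ccc(OC)cc1OC)[C@H]2c1cc(O)cc2c1C(=O)OC(C)(C)O2 | intermediate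
20 | 2-[(2S,3S)-6-bromo-2-(2,4-dimethoxyphenyl)-4-methoxy-2,3-dihydro-1-benzofuran-3-yl]-4,6-dihydroxybenzoic acid | Brc1cc(OC)c2c(c1)O[C@H](c1ccc(OC)cc1OC)[C@H]2c1cc(O)cc(O)c1C(=O)O | intermediate (not isolated)
21 | 5-[(2S,3S)-6-bromo-2-(2,4-dimethoxyphenyl)-4-methoxy-2,3-dihydro-1-benzofuran-3-yl]benzene-1,3-diol | Brc1cc(OC)c2c(c1)O[C@H](c1ccc(OC)cc1OC)[C@H]2c1cc(O)cc(O)c1 | intermediate
22 | (2S,3S)-6-bromo-2-(2,4-dimethoxyphenyl)-3-(3,5-dimethoxyphenyl)-4-methoxy-2,3-dihydro-1-benzofuran | Brc1cc(OC)c2c(c1)O[C@H](c1ccc(OC)cc1OC)[C@H]2c1cc(OC)cc(OC)c1 | intermediate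
23 | 4-methoxybenzyl chloride | COc1ccc(CCl)cc1 | starting material
24 | 4-bromo-2-methoxy-6-[(4-methoxybenzyl)oxy]benzaldehyde | COc1ccc(COc2cc(Br)cc(OC)c2C=O)cc1 | intermediate
25 | [(2S,3S)-2-(2,4-dimethoxyphenyl)-3-(3,5-dimethoxyphenyl)-4-methoxy-2,3-dihydro-1-benzofuran-6-yl]lithium | [Li]c1cc(OC)c2c(c1)O[C@H](c1ccc(OC)cc1OC)[C@H]2c1cc(OC)cc(OC)c1 | intermediate (not isolated)
26 | {4-bromo-2-methoxy-6-[(4-methoxybenzyl)oxy]phenyl}[(2S,3S)-2-(2,4-dimethoxyphenyl)-3-(3,5-dimethoxyphenyl)-4-methoxy-2,3-dihydro-1-benzofuran-6-yl]methanol (both carbinol epimers) | OC(c1cc(OC)c2c(c1)O[C@H](c1ccc(OC)cc1OC)[C@H]2c1cc(OC)cc(OC)c1)c1c(OC)cc(Br)cc1OCc1ccc(OC)cc1 | intermediate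
27 | {4-bromo-2-methoxy-6-[(4-methoxybenzyl)oxy]phenyl}[(2S,3S)-2-(2,4-dimethoxyphenyl)-3-(3,5-dimethoxyphenyl)-4-methoxy-2,3-dihydro-1-benzofuran-6-yl]methanone | O=C(c1cc(OC)c2c(c1)O[C@H](c1ccc(OC)cc1OC)[C@H]2c1cc(OC)cc(OC)c1)c1c(OC)cc(Br)cc1OCc1ccc(OC)cc1 | intermediate
28 | hydrazone of 27 (C=N geometry not defined) | NN=C(c1cc(OC)c2c(c1)O[C@H](c1ccc(OC)cc1OC)[C@H]2c1cc(OC)cc(OC)c1)c1c(OC)cc(Br)cc1OCc1ccc(OC)cc1 | intermediate
29 | (2S,3S)-6-[{4-bromo-2-methoxy-6-[(4-methoxybenzyl)oxy]phenyl}(diazo)methyl]-2-(2,4-dimethoxyphenyl)-3-(3,5-dimethoxyphenyl)-4-methoxy-2,3-dihydro-1-benzofuran | [N-]=[N+]=C(c1cc(OC)c2c(c1)O[C@H](c1ccc(OC)cc1OC)[C@H]2c1cc(OC)cc(OC)c1)c1c(OC)cc(Br)cc1OCc1ccc(OC)cc1 | intermediate (not isolated)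
30 | (2S,3S)-6-[(2R,3S)-6-bromo-4-methoxy-2-(4-methoxyphenyl)-2,3-dihydro-1-benzofuran-3-yl]-2-(2,4-dimethoxyphenyl)-3-(3,5-dimethoxyphenyl)-4-methoxy-2,3-dihydro-1-benzofuran (unit 1 cis) | Brc1cc(OC)c2c(c1)O[C@@H](c1ccc(OC)cc1)[C@H]2c1cc(OC)c2c(c1)O[C@H](c1ccc(OC)cc1OC)[C@H]2c1cc(OC)cc(OC)c1 | intermediate
31 | (2S,3S)-6-[(2S,3S)-6-bromo-4-methoxy-2-(4-methoxyphenyl)-2,3-dihydro-1-benzofuran-3-yl]-2-(2,4-dimethoxyphenyl)-3-(3,5-dimethoxyphenyl)-4-methoxy-2,3-dihydro-1-benzofuran (unit 1 trans) | Brc1cc(OC)c2c(c1)O[C@H](c1ccc(OC)cc1)[C@H]2c1cc(OC)c2c(c1)O[C@H](c1ccc(OC)cc1OC)[C@H]2c1cc(OC)cc(OC)c1 | intermediate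
32 | 4-methoxystyrene | C=Cc1ccc(OC)cc1 | starting material
33 | (2S,3S)-2-(2,4-dimethoxyphenyl)-3-(3,5-dimethoxyphenyl)-4-methoxy-6-{(2S,3S)-4-methoxy-2-(4-methoxyphenyl)-6-[(E)-2-(4-methoxyphenyl)ethenyl]-2,3-dihydro-1-benzofuran-3-yl}-2,3-dihydro-1-benzofuran | COc1ccc(/C=C/c2cc(OC)c3c(c2)O[C@H](c2ccc(OC)cc2)[C@H]3c2cc(OC)c3c(c2)O[C@H](c2ccc(OC)cc2OC)[C@H]3c2cc(OC)cc(OC)c2)cc1 | intermediate
34 | CNP0118407.1, 4-[(2S,3S)-3-(3,5-dihydroxyphenyl)-4-hydroxy-6-{(2S,3S)-4-hydroxy-2-(4-hydroxyphenyl)-6-[(E)-2-(4-hydroxyphenyl)ethenyl]-2,3-dihydro-1-benzofuran-3-yl}-2,3-dihydro-1-benzofuran-2-yl]benzene-1,3-diol | Oc1ccc(/C=C/c2cc(O)c3c(c2)O[C@H](c2ccc(O)cc2)[C@H]3c2cc(O)c3c(c2)O[C@H](c2ccc(O)cc2O)[C@H]3c2cc(O)cc(O)c2)cc1 | target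

**Step count and risks**

Total: 20 steps. Longest linear sequence: 18 steps (1 to 34 through steps 1–7, 9–12 and 14–20).

Step 20 (global demethylation). Eight ethers must be cleaved, and once the para oxygens are unmasked the Lewis acid can ionise the benzylic C2–O1 and C2'–O1' bonds. With the stilbene present, the cations may be captured irreversibly by the alkene of another molecule, and partly cleaved material may be lost on isolation. The fallback removes the methyl groups before the stilbene exists and makes the last operation a mild methanolysis. It sets out from 31. BBr3 in CH2Cl2 (−78 → 0 °C) gives the heptaphenol bromide F7, in which ring opening can only be followed by reclosure to the trans rings. Ac2O and pyridine convert it into the chromatographable heptaacetate F8. A Heck reaction of F8 with 4-acetoxystyrene (Pd(OAc)2, P(o-tol)3, Et3N, MeCN, 80 °C) gives the octaacetate F9. K2CO3 in MeOH at 0 °C releases the phenols, and the route is rejoined at 34.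

Step 16 (hydrazone formation). Condensation at a carbonyl group shielded by two ortho alkoxy groups may stall, and prolonged forcing with hydrazine invites azine formation. The fallback replaces carbonyl condensation by transimination of an N-unsubstituted ketimine, which loses ammonia irreversibly. It sets out from 24 and from aryllithium 25 (made from 22 as in step 14). Aldehyde 24 is converted with I2 and aqueous NH3 in THF into 4-bromo-2-methoxy-6-[(4-methoxybenzyl)oxy]benzonitrile F4. Aryllithium 25 is transmetalated with MgBr2·OEt2 to the arylmagnesium bromide F5, which does not exchange with the aryl bromide of F4. Addition of F5 to F4 (CuBr cat., THF, 60 °C) and a methanol quench give the N–H ketimine F6. Hydrazine hydrate with acetic acid in ethanol at 60 °C then gives hydrazone 28, where the route is rejoined.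

Step 9 (dianion acylation). Proton transfer from C3' of the acyl imidazolide to the strongly basic dianion (ketene formation) and O-acylation may compete with C-acylation at the hindered carbonyl group, costing conversion and eroding the trans configuration. The fallback uses soft enolisation without strong base. It sets out from 12 and from dienolate 14 (made from 13 as in step 8). Acylation of 14 with allyl malonyl chloride gives allyl 4-(2,2-dimethyl-4-oxo-4H-1,3-dioxin-6-yl)-3-oxobutanoate F1. Acid 12 is converted with 1-chloro-N,N,2-trimethylprop-1-en-1-amine (CH2Cl2, 0 °C) into the acid chloride F2. MgCl2 and pyridine in CH2Cl2 at 0 °C C-acylate the magnesium enolate of F1 at its doubly activated methylene group to give the triketo allyl ester F3. Pd(PPh3)4 with morpholine in THF at rt removes the allyl group (Tsuji–Trost deallylation), and the beta-keto acid decarboxylates to diketo-dioxinone 18, where the route is rejoined.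

Further compounds
F1 | step 9 | allyl 4-(2,2-dimethyl-4-oxo-4H-1,3-dioxin-6-yl)-3-oxobutanoate | C=CCOC(=O)CC(=O)CC1=CC(=O)OC(C)(C)O1
F2 | step 9 | (2S,3S)-6-bromo-2-(2,4-dimethoxyphenyl)-4-methoxy-2,3-dihydro-1-benzofuran-3-carbonyl chloride | Brc1cc(OC)c2c(c1)O[C@H](c1ccc(OC)cc1OC)[C@H]2C(=O)Cl
F3 | step 9 | allyl 2-{[(2S,3S)-6-bromo-2-(2,4-dimethoxyphenyl)-4-methoxy-2,3-dihydro-1-benzofuran-3-yl]carbonyl}-4-(2,2-dimethyl-4-oxo-4H-1,3-dioxin-6-yl)-3-oxobutanoate (configuration at the acylated carbon not defined) | Brc1cc(OC)c2c(c1)O[C@H](c1ccc(OC)cc1OC)[C@H]2C(=O)C(C(=O)OCC=C)C(=O)CC1=CC(=O)OC(C)(C)O1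
F4 | step 16 | 4-bromo-2-methoxy-6-[(4-methoxybenzyl)oxy]benzonitrile | COc1ccc(COc2cc(Br)cc(OC)c2C#N)cc1
F5 | step 16 | bromo[(2S,3S)-2-(2,4-dimethoxyphenyl)-3-(3,5-dimethoxyphenyl)-4-methoxy-2,3-dihydro-1-benzofuran-6-yl]magnesium | Br[Mg]c1cc(OC)c2c(c1)O[C@H](c1ccc(OC)cc1OC)[C@H]2c1cc(OC)cc(OC)c1
F6 | step 16 | 1-{4-bromo-2-methoxy-6-[(4-methoxybenzyl)oxy]phenyl}-1-[(2S,3S)-2-(2,4-dimethoxyphenyl)-3-(3,5-dimethoxyphenyl)-4-methoxy-2,3-dihydro-1-benzofuran-6-yl]methanimine | N=C(c1cc(OC)c2c(c1)O[C@H](c1ccc(OC)cc1OC)[C@H]2c1cc(OC)cc(OC)c1)c1c(OC)cc(Br)cc1OCc1ccc(OC)cc1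
F7 | step 20 | 4-[(2S,3S)-6-[(2S,3S)-6-bromo-4-hydroxy-2-(4-hydroxyphenyl)-2,3-dihydro-1-benzofuran-3-yl]-3-(3,5-dihydroxyphenyl)-4-hydroxy-2,3-dihydro-1-benzofuran-2-yl]benzene-1,3-diol | Brc1cc(O)c2c(c1)O[C@H](c1ccc(O)cc1)[C@H]2c1cc(O)c2c(c1)O[C@H](c1ccc(O)cc1O)[C@H]2c1cc(O)cc(O)c1
F8 | step 20 | heptaacetate of F7 | Brc1cc(OC(C)=O)c2c(c1)O[C@H](c1ccc(OC(C)=O)cc1)[C@H]2c1cc(OC(C)=O)c2c(c1)O[C@H](c1ccc(OC(C)=O)cc1OC(C)=O)[C@H]2c1cc(OC(C)=O)cc(OC(C)=O)c1
F9 | step 20 | octaacetate of 34 | CC(=O)Oc1ccc(/C=C/c2cc(OC(C)=O)c3c(c2)O[C@H](c2ccc(OC(C)=O)cc2)[C@H]3c2cc(OC(C)=O)c3c(c2)O[C@H](c2ccc(OC(C)=O)cc2OC(C)=O)[C@H]3c2cc(OC(C)=O)cc(OC(C)=O)c2)cc1
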